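(The constants were set for the occasion; the run is a simulation.)

I followed one ratio through these flasks: the rate of the side step over the rates of the two steps that make target.

    substrate → target (k1 = 0.0245 s⁻¹)
    substrate + target → side product (k2 = 46.3 M⁻¹ s⁻¹)
    substrate + 2 target → 3 target (k3 = 1.13 × 10⁶ M⁻² s⁻¹)

| flask | substrate | time |
|---|---|---|
| Tuesday's | 1.0 mM | 2.5 s |
| Wednesday's | 2.0 mM | 2.5 s |
| Friday's | 4.0 mM | 2.5 s |
| Saturday's | 8.0 mM | 2.5 s |
| Sunday's | 15 mM | 2.5 s |

- percentages count the substrate that a species holds: one side product counts as two
- a step written with two of one species runs at k times the square of its concentration and takes two of it each time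
- "hardly changes" means that all values lie within two and a half points (for a concentration: within two and a half percent of the largest)
- run time (Tuesday's): 2.5 s

* share of target in all that became target or side product for Tuesday's, Wednesday's, Friday's, Saturday's, Sunday's, in this order
* how that number moves from the first to the last of them (hardly changes / falls, then rises / rises all the way / rises, then falls / falls all the way)

I reckoned that the first arrow, by itself and with substrate barely touched, lays down about 6.12 % of the charge in 2.5 s. But the second arrow grows with target, so the side step gains as target builds. The third arrow grows with the square of target, so it catches the first at some level. On Tuesday's charge that level came to 14.7 %, and I called it the crossing fraction, the part of the charge held as target when the autocatalytic step runs as fast as the plain one. It shrinks as the charge grows, to 7.36 % on Wednesday's, 3.68 % on Friday's, 1.84 % on Saturday's and 0.982 % on Sunday's.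

Substrate multiplies each of the three rates and cancels, so my ratio hangs on target, and it peaks exactly at the crossing, at 13.9 %. So I held 6.12 % against each crossing fraction: as an estimate it lay well below Tuesday's and close beneath Wednesday's, but above Friday's, Saturday's and Sunday's. I scored each shape by how far the first and last charges lay on the side of the crossing that it needs, and the choice came to falls, then rises, but I got no figures for the row by hand.

The forecast gave 90 %, 82.9 %, 84.8 %, 95.7 % and 97.4 %, with the shape falls, then rises, holding that Saturday's and Sunday's flasks “pass through the lossy window quickly”.

The flasks gave 90.0 %, 82.9 %, 84.5 %, 95.7 % and 97.4 %, and the row went: falls, then rises. It turned at a charge of 3.1 mM, above Wednesday's charge and below Friday's. Wednesday's target ended at 6.62 %, under its crossing fraction of 7.36 %. Friday's target stood at 3.40 % after 1.25 s, still under its crossing fraction of 3.68 %, and after 2.50 s it stood far past that fraction, at 22.5 %.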